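In a first-order flask the percent of substrate left after a given count of half-lives does not depend on the starting concentration, so the count is the quantity to carry.

| flask | substrate | coupling partner | free catalyst | temperature | remark | time |
|---|---|---|---|---|---|---|
| epsilon | 0.061 M | 1.5 equiv | 1 mol% | 25 °C | run made earlier |  |
| eta | 0.13 M | 1.5 equiv | 1 mol% | 50 °C | run made earlier |  |
| zeta | 0.18 M | 1.5 equiv | 1 mol% | 25 °C | run made earlier |  |
| alpha | 0.076 M | 1.5 equiv | 0.65 mol% | 50 °C | run made earlier |  |
| summer | 0.076 M | 3.00 equiv | 1 mol% | 70 °C |  | 2.5 h |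
| midnight | 0.076 M | 1.50 equiv | 1 mol% | 70 °C |  | 2.5 h |
| winter | 0.15 M | 1.50 equiv | 0.3 mol% | 70 °C |  | 2.5 h |
| dusk | 0.25 M | 4.50 equiv | 1 mol% | 70 °C |  | 2.5 h |
| spring | 0.12 M | 1.50 equiv | 1 mol% | 30 °C |  | 2.5 h |

| epsilon: time / h | epsilon: target / % | eta: time / h | eta: target / % | zeta: time / h | zeta: target / % | alpha: time / h | alpha: target / % |
|---|---|---|---|---|---|---|---|
| 2.00 | 1.5 | 0.500 | 9.1 | 2.00 | 2.3 | 0.500 | 5.6 |
| 4.00 | 4.8 | 2.00 | 32.0 | 4.00 | 4.9 | 1.00 | 10.4 |
| 6.00 | 6.1 | 4.00 | 53.2 | 6.00 | 7.4 | 2.00 | 19.9 |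
| 12.0 | 14.9 | 5.00 | 61.1 | 12.0 | 13.5 | 4.00 | 37.2 |
| 25.0 | 26.5 | 6.00 | 68.3 | 25.0 | 24.1 | 6.00 | 52.2 |

(scatter of a reading: 0.5 percentage points)



- ranking by amount of target, in percent of the substrate charged, from high to low, at 2.5 h (summer / midnight / winter / dusk / spring)
- the same order at 8.0 min (summer / midnight / winter / dusk / spring)
- the amount of target, in percent of the substrate charged of the flask you put first, at 2.5 h
- the amount of target, in percent of the substrate charged of the flask you put last, at 2.5 h

Alpha stands near eta: both run at 50 °C with 1.5 equiv, though they differ in substrate and in catalyst, and after 6.00 h eta holds 68.3 % of target, more than alpha's 52.2 %. Read from those last readings, the substrate half-life is 3.62 h in eta and 5.63 h in alpha. Eta ends higher because it has run 1.66 half-lives, against 1.06. The half-lives stand in the ratio 1.56, and the catalyst loadings in the ratio 1.54. At 25 °C, epsilon and zeta differ 2.95-fold in substrate, yet their last readings give half-lives of 56.3 h and 62.8 h.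

Their mean, 59.6 h, exceeds eta's half-life by a factor of 16.5 over 25.0 degrees. Taking an equal factor per equal step of degrees gives my own figure, the half-life of substrate at 1 mol%, 1.50 equiv and spring's temperature: 34.0 h. Spring therefore counts 0.0735 half-lives and should hold 4.97 % of target at 2.5 h.

The forecast, reasoning from “catalyst tied up by partner”, gives midnight > summer > dusk > winter > spring at 2.5 h and midnight > summer > dusk > winter > spring at 8.0 min, with 96 % on top and 5.3 % at the bottom.

The flask gives summer > midnight > dusk > winter > spring at 2.5 h and dusk > summer > midnight > winter > spring at 8.0 min, with 95.8 % on top and 5.59 % at the bottom. At 2.5 h the two part over first place, where summer's 95.8 % stands above midnight's 88.2 %.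

    coupling partner + catalyst intermediate A → catalyst intermediate B (k = 0.910 M⁻¹ s⁻¹, Ea = 66.0 kJ mol⁻¹)
    substrate + free catalyst ⇌ catalyst intermediate A (K = 21.0 M⁻¹, k = 1.40 M⁻¹ s⁻¹, Ea = 40.0 kJ mol⁻¹, ΔH = −65.0 kJ mol⁻¹)
    2 catalyst intermediate B → spent catalyst (k = 1.20 M⁻¹ s⁻¹, Ea = 38.0 kJ mol⁻¹)
    catalyst intermediate D → free catalyst + target (k = 3.50 s⁻¹, Ea = 88.0 kJ mol⁻¹)
    catalyst intermediate B ⇌ catalyst intermediate C (K = 1.90, k = 0.200 s⁻¹, Ea = 74.0 kJ mol⁻¹, ΔH = −48.0 kJ mol⁻¹)
    catalyst intermediate C ⇌ by-product + catalyst intermediate D (K = 5.70 M, k = 0.0960 s⁻¹, Ea = 100 kJ mol⁻¹, ΔH = −67.0 kJ mol⁻¹)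
    (constants at 70 °C)

The repeat of spring at 55 °C, one factor 16.5 faster by the count, should reach 56.9 % and reaches 52.7 %. Spring itself holds 65.1 % of its catalyst in catalyst intermediate C, its resting state at 2.50 h, and 93 % of its substrate is still there, so the flask has not come to rest. Ten times the time makes 0.735 half-lives by the count, so 39.9 % of target, and spring stands at 42.0 %.

(Readings and results come from a simulation with made-up constants.)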